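**Retrosynthetic overview**
- Feature used: ring A carries oxygen on C5, C7 and C8a in the alternating (phloroglucinol, polyketide) pattern, with the extra O8, and is fused to pyranone ring C at C4a–C8a. C5 can therefore be an ester carbon on the pyranone, and C6–C7–C8 a ketone arm on the neighbouring ring carbon.
- Target ⇐ hydrogenolysis of three benzyl ethers ⇐ sulfation of the free 7-OH of 8-(benzyloxy)-5,7-dihydroxyflavone (the 5-OH is chelated to the C4 carbonyl).
- Ring A ⇐ Claisen disconnection of C5–C6 ⇒ methyl 6-aryl-2-[1-(benzyloxy)-2-oxopropyl]-4-oxopyran-3-carboxylate.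
- Side chain (C7–C8 bond) ⇐ lateral acetylation of the 2-(benzyloxymethyl)pyranone. Ring C ⇐ C-acylation of methyl 4-(benzyloxy)-3-oxobutanoate with the arylpropioloyl chloride and 6-endo-dig O-closure. Acid chloride ⇐ 3,4-bis(benzyloxy)benzaldehyde (Corey–Fuchs, CO2).
- Ring order: ring B is bought, ring C is closed in step 4, ring A in step 6.

Key step: step 6

Assumption: the target is taken as drawn, the free hydrogen sulfate. Aryl hydrogen sulfates hydrolyse under their own acidity, so the sulfate is carried as its sodium salt and protonated only in the last operation, in the cold.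

Step 1
Reactants: 1 3,4-bis(benzyloxy)benzaldehyde
Product: 2 1,2-bis(benzyloxy)-4-(2,2-dibromoethenyl)benzene
Conditions: CBr4, PPh3, Zn dust, CH2Cl2, 0 °C → rt
Reagents that add atoms: carbon tetrabromide, BrC(Br)(Br)Br
Why: Corey–Fuchs dibromo-olefination, in which the ylide Ph3P=CBr2 formed from CBr4, PPh3 and Zn converts the aryl aldehyde into the 1,1-dibromoalkene under neutral conditions that leave the benzyl ethers untouched.

Step 2
Reactants: 2 1,2-bis(benzyloxy)-4-(2,2-dibromoethenyl)benzene
Product: 4 3-[3,4-bis(benzyloxy)phenyl]prop-2-ynoic acid, via lithium acetylide 3 (not isolated)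
Conditions: n-BuLi (2.2 equiv), THF, −78 °C; then CO2, −78 °C → rt; aq HCl
Reagents that add atoms: carbon dioxide, O=C=O
Why: Second stage of the Corey–Fuchs sequence, in which two equivalents of n-BuLi effect elimination and bromine–lithium exchange to the lithium acetylide, which should be carboxylated by CO2 at low temperature before any benzylic metalation can compete.

Step 3
Reactants: 4 3-[3,4-bis(benzyloxy)phenyl]prop-2-ynoic acid
Product: 5 3-[3,4-bis(benzyloxy)phenyl]prop-2-ynoyl chloride
Conditions: (COCl)2, DMF (cat.), CH2Cl2, 0 °C → rt; used crude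
Reagents that add atoms: oxalyl chloride, ClC(=O)C(Cl)=O
Why: Standard acid chloride formation through the chloroiminium species from DMF and oxalyl chloride, kept at or below room temperature so that HCl does not add to the electron-rich alkyne.

Step 4
Reactants: 5 3-[3,4-bis(benzyloxy)phenyl]prop-2-ynoyl chloride; 6 methyl 4-(benzyloxy)-3-oxobutanoate
Product: 8 methyl 2-[(benzyloxy)methyl]-6-[3,4-bis(benzyloxy)phenyl]-4-oxo-4H-pyran-3-carboxylate, via acylated keto ester 7 (not isolated)
Conditions: MgCl2, pyridine, CH2Cl2, 0 °C → rt; aq HCl wash; then Et3N, MeCN, 40 °C (crude 7 carried on)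
Reagents that add atoms: none
Why: Soft-enolisation C-acylation of the chelated magnesium enolate of the β-keto ester should give the 2-alkynoyl tricarbonyl compound, whose ketone enol oxygen then adds to the ynone β-carbon in a 6-endo-dig oxa-Michael closure (the classical pyranone synthesis from arylpropioloyl chlorides and β-dicarbonyl compounds), and because the ketone oxygen and not the ester oxygen closes the ring the ester ends on C3 of ring C.

Step 5
Reactants: 8 methyl 2-[(benzyloxy)methyl]-6-[3,4-bis(benzyloxy)phenyl]-4-oxo-4H-pyran-3-carboxylate; 9 N-acetylimidazole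
Product: 10 methyl 6-[3,4-bis(benzyloxy)phenyl]-2-[1-(benzyloxy)-2-oxopropyl]-4-oxo-4H-pyran-3-carboxylate (racemic)
Conditions: LiN(SiMe3)2 (2.2 equiv), THF, −78 °C; then 9; AcOH quench at −78 °C
Reagents that add atoms: none
Why: Lateral (vinylogous) Claisen acylation of a 2-alkyl-4-pyranone, in which the CH2 on pyranone C2 is the vinylogous α-position of both the C4 ketone and the C3 ester, its lithium dienolate should be C-acylated at the exocyclic carbon by the acyl imidazole because only that site restores the pyranone, and the second equivalent of base holds the more acidic product as its enolate until the cold acidic quench; the new side-chain centre is formed racemic and disappears in step 6.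

Step 6
Reactants: 10 methyl 6-[3,4-bis(benzyloxy)phenyl]-2-[1-(benzyloxy)-2-oxopropyl]-4-oxo-4H-pyran-3-carboxylate
Product: 12 8-(benzyloxy)-2-[3,4-bis(benzyloxy)phenyl]-5,7-dihydroxy-4H-chromen-4-one, via cyclic triketone tautomer 11 (not isolated)
Conditions: LiN(SiMe3)2 (4 equiv), THF, −78 °C → rt; aq HCl
Reagents that add atoms: none
Why: Proposed new method: LiN(SiMe3)2 should first deprotonate the doubly activated C–H between the ketone and the pyranone (the future C8) and then, at least reversibly, the acetyl methyl group, whose carbon (the future C6) adds to the ester carbonyl (the future C5) with loss of methoxide to give the cyclic triketone 11, which enolises at once to the aromatic ring A and so makes the C-acylation irreversible. The closest known reaction type is the biomimetic Claisen cyclisation of 3,5,7-triketo esters to acylphloroglucinols, together with the terminal-carbon reactivity of β-dicarbonyl dianions. Ring A closes in the 6-exo-trig mode onto the ester C=O, which its two ortho neighbours should twist out of the pyranone plane so that its π* orbital faces the in-plane nucleophile and takes little of the charge of the first anion. No stereocentre is formed, and the racemic side-chain centre of 10 becomes the sp2 carbon C8. The step needs C- over O-acylation and closure through the methyl carbon only: the central carbon could give only a four-membered ring, attack on the C4 carbonyl would need a bridged bicycle across the planar pyranone, the enol lactone from O-attack can be reopened by methoxide whereas the arene cannot, and the hindered amide base should not add to the electrophilic positions of ring C.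

Step 7
Reactants: 12 8-(benzyloxy)-2-[3,4-bis(benzyloxy)phenyl]-5,7-dihydroxy-4H-chromen-4-one
Product: 14 sodium 8-(benzyloxy)-2-[3,4-bis(benzyloxy)phenyl]-5-hydroxy-4-oxo-4H-chromen-7-yl sulfate, via pyridinium sulfate salt 13 (not isolated)
Conditions: SO3·pyridine (2 equiv), pyridine, rt; then aq NaHCO3
Reagents that add atoms: sulfur trioxide–pyridine complex, [O-]S(=O)(=O)[n+]1ccccc1; sodium hydrogen carbonate, [Na+].OC(=O)[O-]
Why: O-Sulfation of a phenol with the SO3·pyridine complex should go to the 7-OH because the only other free hydroxyl, the 5-OH, is locked in a hydrogen bond to the C4 carbonyl (the usual selectivity of 5,7-dihydroxyflavones), and exchange to the sodium salt removes pyridine, which would slow the hydrogenolysis that follows.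

Step 8
Reactants: 14 sodium 8-(benzyloxy)-2-[3,4-bis(benzyloxy)phenyl]-5-hydroxy-4-oxo-4H-chromen-7-yl sulfate
Product: 16 8-hydroxyluteolin 7-sulfate, 2-(3,4-dihydroxyphenyl)-5,8-dihydroxy-4-oxo-4H-chromen-7-yl hydrogen sulfate, via sodium salt of the target 15 (not isolated)
Conditions: H2 (1 atm), 10% Pd/C, MeOH/THF, rt; filtration under Ar; then aq HCl (1.0 equiv), 0 °C; C18 desalting, lyophilisation
Reagents that add atoms: none
Why: Catalytic hydrogenolysis should cleave the three aryl benzyl ethers while the aryl sulfate monoester and the flavone C2–C3 double bond stay inert to H2 over Pd/C at room temperature, exclusion of air protects the 5,8-hydroquinone-type ring A, and one equivalent of HCl in the cold releases the hydrogen sulfate without hydrolysing it.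

**Compound list**
1 | 3,4-bis(benzyloxy)benzaldehyde | O=Cc1ccc(OCc2ccccc2)c(OCc2ccccc2)c1 | starting material
2 | 1,2-bis(benzyloxy)-4-(2,2-dibromoethenyl)benzene | BrC(Br)=Cc1ccc(OCc2ccccc2)c(OCc2ccccc2)c1 | intermediate
3 | {[3,4-bis(benzyloxy)phenyl]ethynyl}lithium | [Li]C#Cc1ccc(OCc2ccccc2)c(OCc2ccccc2)c1 | intermediate
4 | 3-[3,4-bis(benzyloxy)phenyl]prop-2-ynoic acid | OC(=O)C#Cc1ccc(OCc2ccccc2)c(OCc2ccccc2)c1 | intermediate
5 | 3-[3,4-bis(benzyloxy)phenyl]prop-2-ynoyl chloride | ClC(=O)C#Cc1ccc(OCc2ccccc2)c(OCc2ccccc2)c1 | intermediate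
6 | methyl 4-(benzyloxy)-3-oxobutanoate | COC(=O)CC(=O)COCc1ccccc1 | starting material
7 | methyl 4-(benzyloxy)-2-{3-[3,4-bis(benzyloxy)phenyl]prop-2-ynoyl}-3-oxobutanoate (drawn as the triketo tautomer, present as enol) | COC(=O)C(C(=O)COCc1ccccc1)C(=O)C#Cc1ccc(OCc2ccccc2)c(OCc2ccccc2)c1 | intermediate
8 | methyl 2-[(benzyloxy)methyl]-6-[3,4-bis(benzyloxy)phenyl]-4-oxo-4H-pyran-3-carboxylate | COC(=O)c1c(COCc2ccccc2)oc(-c2ccc(OCc3ccccc3)c(OCc3ccccc3)c2)cc1=O | intermediate
9 | N-acetylimidazole | CC(=O)n1ccnc1 | starting material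
10 | methyl 6-[3,4-bis(benzyloxy)phenyl]-2-[1-(benzyloxy)-2-oxopropyl]-4-oxo-4H-pyran-3-carboxylate (racemic) | COC(=O)c1c(C(OCc2ccccc2)C(C)=O)oc(-c2ccc(OCc3ccccc3)c(OCc3ccccc3)c2)cc1=O | intermediate
11 | 8-(benzyloxy)-2-[3,4-bis(benzyloxy)phenyl]-6H-chromene-4,5,7(8H)-trione (racemic keto tautomer) | O=C1CC(=O)C(OCc2ccccc2)c2oc(-c3ccc(OCc4ccccc4)c(OCc4ccccc4)c3)cc(=O)c12 | intermediate
12 | 8-(benzyloxy)-2-[3,4-bis(benzyloxy)phenyl]-5,7-dihydroxy-4H-chromen-4-one | O=c1cc(-c2ccc(OCc3ccccc3)c(OCc3ccccc3)c2)oc2c(OCc3ccccc3)c(O)cc(O)c12 | intermediate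
13 | pyridinium 8-(benzyloxy)-2-[3,4-bis(benzyloxy)phenyl]-5-hydroxy-4-oxo-4H-chromen-7-yl sulfate | O=c1cc(-c2ccc(OCc3ccccc3)c(OCc3ccccc3)c2)oc2c(OCc3ccccc3)c(OS(=O)(=O)[O-])cc(O)c12.c1cc[nH+]cc1 | intermediate
14 | sodium 8-(benzyloxy)-2-[3,4-bis(benzyloxy)phenyl]-5-hydroxy-4-oxo-4H-chromen-7-yl sulfate | O=c1cc(-c2ccc(OCc3ccccc3)c(OCc3ccccc3)c2)oc2c(OCc3ccccc3)c(OS(=O)(=O)[O-])cc(O)c12.[Na+] | intermediate
15 | sodium 2-(3,4-dihydroxyphenyl)-5,8-dihydroxy-4-oxo-4H-chromen-7-yl sulfate | O=c1cc(-c2ccc(O)c(O)c2)oc2c(O)c(OS(=O)(=O)[O-])cc(O)c12.[Na+] | intermediate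
16 | 8-hydroxyluteolin 7-sulfate, 2-(3,4-dihydroxyphenyl)-5,8-dihydroxy-4-oxo-4H-chromen-7-yl hydrogen sulfate | O=c1cc(-c2ccc(O)c(O)c2)oc2c(O)c(OS(=O)(=O)O)cc(O)c12 | target

**Step count and risk**
Total step count: 8. Longest linear sequence: 8 steps, from 1.

Steps most likely to fail:

1. Step 6 (proposed new method). The ester carbonyl sits next to a delocalised anion and may resist attack by carbon. O-acylation to the enol lactone, or base-induced opening of ring C, could then take over. The fallback takes ring A from a preformed phloroglucinol unit and introduces O8 by Elbs persulfate oxidation; it sets out from 1 and returns to the route at 12.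
   - Claisen–Schmidt condensation of 1 with commercial 1-[2-hydroxy-4,6-bis(methoxymethoxy)phenyl]ethanone (KOH, EtOH) should give the chalcone (E)-3-[3,4-bis(benzyloxy)phenyl]-1-[2-hydroxy-4,6-bis(methoxymethoxy)phenyl]prop-2-en-1-one F1.
   - I2 (cat.) in DMSO at 110 °C should close and dehydrogenate it to 2-[3,4-bis(benzyloxy)phenyl]-5,7-bis(methoxymethoxy)-4H-chromen-4-one F2.
   - HCl in MeOH should remove both acetals to give 2-[3,4-bis(benzyloxy)phenyl]-5,7-dihydroxy-4H-chromen-4-one F3.
   - Allyl bromide and K2CO3 in acetone should alkylate only the non-chelated 7-hydroxyl, giving 7-(allyloxy)-2-[3,4-bis(benzyloxy)phenyl]-5-hydroxy-4H-chromen-4-one F4.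
   - Elbs oxidation (K2S2O8, aq KOH/pyridine, 0 °C → rt) should attack para to the 5-phenoxide and give potassium 7-(allyloxy)-2-[3,4-bis(benzyloxy)phenyl]-5-hydroxy-4-oxo-4H-chromen-8-yl sulfate F5.
   - Warm dilute HCl should hydrolyse this to 7-(allyloxy)-2-[3,4-bis(benzyloxy)phenyl]-5,8-dihydroxy-4H-chromen-4-one F6.
   - Benzyl bromide and K2CO3 should alkylate the free 8-hydroxyl (the 5-OH stays chelated) to give 7-(allyloxy)-8-(benzyloxy)-2-[3,4-bis(benzyloxy)phenyl]-5-hydroxy-4H-chromen-4-one F7.
   - Pd(PPh3)4 with morpholine should remove the allyl group and deliver 12.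

2. Step 5. The stabilised, hindered dienolate may be acylated on oxygen or not at all, or the product enolate may close onto the ester before the quench. The fallback forms the C7–C8 bond by aldol addition and adjusts the oxidation level afterwards; it sets out from 8 and returns at 10.
   - The lithium dienolate of 8 (LiN(SiMe3)2, THF, −78 °C) would be treated with acetaldehyde and quenched cold with AcOH, to forestall lactonisation of the aldolate onto the neighbouring ester. This should give methyl 6-[3,4-bis(benzyloxy)phenyl]-2-[1-(benzyloxy)-2-hydroxypropyl]-4-oxo-4H-pyran-3-carboxylate F8 as a mixture of diastereomers.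
   - Both diastereomers should converge on 10 on oxidation with Dess–Martin periodinane (NaHCO3, CH2Cl2).

3. Step 4. The amine may add to or degrade the alkynoyl chloride before C-acylation, or the enol may close in the 5-exo mode to a furanone. The fallback uses the robust alkenoyl analogue and sets the oxidation level of ring C after closure, as in the chalcone-to-flavone route; it sets out from 1 and 6 and returns at 8.
   - Knoevenagel–Doebner condensation of 1 with malonic acid (pyridine, piperidine cat., 90 °C), with decarboxylation in the flask, should give (E)-3-[3,4-bis(benzyloxy)phenyl]prop-2-enoic acid F9.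
   - (COCl)2 with DMF (cat.) should convert it into (E)-3-[3,4-bis(benzyloxy)phenyl]prop-2-enoyl chloride F10.
   - C-acylation of 6 (MgCl2, pyridine, CH2Cl2) should give methyl (E)-4-(benzyloxy)-2-{3-[3,4-bis(benzyloxy)phenyl]prop-2-enoyl}-3-oxobutanoate F11.
   - Oxa-Michael closure (Et3N, MeCN) should give racemic methyl 6-[(benzyloxy)methyl]-2-[3,4-bis(benzyloxy)phenyl]-4-oxo-3,4-dihydro-2H-pyran-5-carboxylate F12.
   - Dehydrogenation with DDQ in dioxane at 80 °C should give 8.

Further compounds
F1 | step 6 | (E)-3-[3,4-bis(benzyloxy)phenyl]-1-[2-hydroxy-4,6-bis(methoxymethoxy)phenyl]prop-2-en-1-one | O=C(/C=C/c1ccc(OCc2ccccc2)c(OCc2ccccc2)c1)c1c(O)cc(OCOC)cc1OCOC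
F2 | step 6 | 2-[3,4-bis(benzyloxy)phenyl]-5,7-bis(methoxymethoxy)-4H-chromen-4-one | COCOc1cc(OCOC)c2c(=O)cc(-c3ccc(OCc4ccccc4)c(OCc4ccccc4)c3)oc2c1
F3 | step 6 | 2-[3,4-bis(benzyloxy)phenyl]-5,7-dihydroxy-4H-chromen-4-one | O=c1cc(-c2ccc(OCc3ccccc3)c(OCc3ccccc3)c2)oc2cc(O)cc(O)c12
F4 | step 6 | 7-(allyloxy)-2-[3,4-bis(benzyloxy)phenyl]-5-hydroxy-4H-chromen-4-one | C=CCOc1cc(O)c2c(=O)cc(-c3ccc(OCc4ccccc4)c(OCc4ccccc4)c3)oc2c1
F5 | step 6 | potassium 7-(allyloxy)-2-[3,4-bis(benzyloxy)phenyl]-5-hydroxy-4-oxo-4H-chromen-8-yl sulfate | C=CCOc1cc(O)c2c(=O)cc(-c3ccc(OCc4ccccc4)c(OCc4ccccc4)c3)oc2c1OS(=O)(=O)[O-].[K+]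
F6 | step 6 | 7-(allyloxy)-2-[3,4-bis(benzyloxy)phenyl]-5,8-dihydroxy-4H-chromen-4-one | C=CCOc1cc(O)c2c(=O)cc(-c3ccc(OCc4ccccc4)c(OCc4ccccc4)c3)oc2c1O
F7 | step 6 | 7-(allyloxy)-8-(benzyloxy)-2-[3,4-bis(benzyloxy)phenyl]-5-hydroxy-4H-chromen-4-one | C=CCOc1cc(O)c2c(=O)cc(-c3ccc(OCc4ccccc4)c(OCc4ccccc4)c3)oc2c1OCc1ccccc1
F8 | step 5 | methyl 6-[3,4-bis(benzyloxy)phenyl]-2-[1-(benzyloxy)-2-hydroxypropyl]-4-oxo-4H-pyran-3-carboxylate (racemic, both diastereomers) | COC(=O)c1c(C(OCc2ccccc2)C(C)O)oc(-c2ccc(OCc3ccccc3)c(OCc3ccccc3)c2)cc1=O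
F9 | step 4 | (E)-3-[3,4-bis(benzyloxy)phenyl]prop-2-enoic acid | OC(=O)/C=C/c1ccc(OCc2ccccc2)c(OCc2ccccc2)c1
F10 | step 4 | (E)-3-[3,4-bis(benzyloxy)phenyl]prop-2-enoyl chloride | ClC(=O)/C=C/c1ccc(OCc2ccccc2)c(OCc2ccccc2)c1
F11 | step 4 | methyl (E)-4-(benzyloxy)-2-{3-[3,4-bis(benzyloxy)phenyl]prop-2-enoyl}-3-oxobutanoate | COC(=O)C(C(=O)COCc1ccccc1)C(=O)/C=C/c1ccc(OCc2ccccc2)c(OCc2ccccc2)c1
F12 | step 4 | methyl 6-[(benzyloxy)methyl]-2-[3,4-bis(benzyloxy)phenyl]-4-oxo-3,4-dihydro-2H-pyran-5-carboxylate (racemic) | COC(=O)C1=C(COCc2ccccc2)OC(c2ccc(OCc3ccccc3)c(OCc3ccccc3)c2)CC1=O
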